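## Retrosynthetic overview

1. Numbering: chromene O1–C8a; side chain C1' (CH2), C2' (C=O), C3' (CH2), C4' and C5' (the two quaternary ring carbons), C6'–C8' (ring CH2), C9' (enone C=O), C10'=C11', C12' (carbinol). The strategy rests on C2 of the pyran ring: it bears O1, a methyl, the ring alkene C3=C4 and the stub C1'–C2', so it maps onto a carbinol carbon with two identical ethynyl groups. One becomes C3/C4, the other C1'/C2', and the choice between them sets C2.
2. The Z-enone comes from semihydrogenation of a C10'≡C11' ynone. The ynone comes from opening a δ-lactone (C9' acyl donor tied to O–C2') with dilithiated 2-methylbut-3-yn-2-ol. The C2' ketone is unveiled late by oxidation.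
3. C2'–C3' is made from a neopentyl-type organocerium (cyclopentane iodide 24) and chromenylacetaldehyde 9, itself from anti-Markovnikov hydration of the spare alkyne of 7.
4. The commercial meso cis-cyclopentane anhydride carries no methyl groups. After alkaloid desymmetrisation, C5' and then C4' are made quaternary by two lactone-enolate methylations, each held cis by the ring fusion.
5. Ring order: benzene and cyclopentane rings are bought; the pyran ring is the only skeletal ring formed (step 4); the lactone rings of steps 7, 10 and 17 are temporary.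

Key step: step 4

Assumption: the enantiomer of the digold complex is taken to be the one that delivers the (S)-alkyne 7. Quinine is taken to give the (1S,2R)-hemiester 11; if this sense proves opposite, quinidine is used and nothing else changes.

## Route

Step 1
Reactants: 1 ethyl acetate; 2 ethynylmagnesium bromide
Product: 3 3-methylpenta-1,4-diyn-3-ol
Conditions: 2 (2.3 equiv), THF, 0 °C → rt; aq. NH4Cl
Reagents that add atoms: none
Why: Twofold addition of the alkynyl Grignard reagent to the ester, through the transient ynone, is the standard route to a tertiary carbinol with two identical substituents.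

Step 2
Reactants: 3 3-methylpenta-1,4-diyn-3-ol
Product: 4 methyl 3-methylpenta-1,4-diyn-3-yl carbonate
Conditions: ClCO2Me, pyridine, DMAP (cat.), CH2Cl2, 0 °C → rt
Reagents that add atoms: methyl chloroformate, COC(=O)Cl
Why: DMAP-catalysed acylation of the tertiary propargylic alcohol with the chloroformate installs the carbonate leaving group that the copper-catalysed etherification needs.

Step 3
Reactants: 4 methyl 3-methylpenta-1,4-diyn-3-yl carbonate; 5 4-methoxy-2-methylphenol
Product: 6 4-methoxy-2-methyl-1-[(3-methylpenta-1,4-diyn-3-yl)oxy]benzene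
Conditions: CuCl2·2H2O (1 mol%), DBU, MeCN, −5 → 0 °C
Reagents that add atoms: none
Why: Copper-catalysed propargylic etherification: a copper acetylide of one ethynyl group expels the carbonate to give a copper allenylidene-type electrophile that the phenoxide captures at the tertiary carbon, a reaction well established for hindered phenols and tertiary propargylic carbonates, the second ethynyl group being a spectator.

Step 4
Reactants: 6 4-methoxy-2-methyl-1-[(3-methylpenta-1,4-diyn-3-yl)oxy]benzene
Product: 7 (2S)-2-ethynyl-6-methoxy-2,8-dimethyl-2H-chromene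
Conditions: the appropriate enantiomer of DTBM-SEGPHOS(AuCl)2 (5 mol%), AgSbF6 (10 mol%), CH2Cl2, −30 → 0 °C, dark
Reagents that add atoms: none
Why: Proposed new method: the cationic monovalent gold centre of the chiral digold bisphosphine complex binds one of the two enantiotopic ethynyl groups of 6 and makes its terminal carbon electrophilic, the only free ortho carbon of the electron-rich aryl ether attacks it in a Friedel–Crafts step (C4–C4a bond), and rearomatisation with protodeauration releases the chromene. The closest known reaction types are the gold-catalysed 6-endo hydroarylation of aryl propargyl ethers to 2H-chromenes and the gold-catalysed enantioselective desymmetrisation of 1,4-diynes by tethered heteroatom nucleophiles, but an arene nucleophile has not been used to desymmetrise a bis-propargylic ether in this way. The pyran ring closes in the 6-endo-dig mode, as is usual for terminal aryl propargyl ethers, 5-exo attack at the internal alkyne carbon next to the fully substituted centre being hindered. The stereocentre C2 arises without any bond being made at C2, purely from which alkyne is consumed, so it is controlled by the chiral ligand on gold alone, the substrate having a mirror plane through C2. The step needs enantiotopic-group selectivity and must stop after one cyclisation: the methyl group ortho to oxygen (later C8–CH3) leaves only one ortho position free, so the second alkyne cannot cyclise and survives as C1'≡C2'. Because the C2–O bond is never broken (no propargyl Claisen or ionisation pathway is needed), the configuration fixed when the alkyne is selected should persist.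

Step 5
Reactants: 7 (2S)-2-ethynyl-6-methoxy-2,8-dimethyl-2H-chromene
Product: 9 2-[(2R)-6-methoxy-2,8-dimethyl-2H-chromen-2-yl]acetaldehyde, via alkenylborane 8 (not isolated)
Conditions: Cy2BH (1.3 equiv), THF, 0 °C → rt; 30% H2O2, pH 7 phosphate buffer, 0 °C
Reagents that add atoms: hydrogen peroxide, OO
Why: Hydroboration–oxidation: the hindered dialkylborane adds anti-Markovnikov to the terminal alkyne far faster than to the disubstituted ring alkene C3=C4, and peroxide oxidation at neutral pH gives the aldehyde without base-induced loss of the β-aryloxy group, so C2 is untouched.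

Step 6
Reactants: 10 cis-cyclopentane-1,2-dicarboxylic anhydride (meso)
Product: 11 (1S,2R)-2-(methoxycarbonyl)cyclopentane-1-carboxylic acid
Conditions: quinine (1.1 equiv), MeOH (3 equiv), toluene, −55 °C; aq. HCl wash (alkaloid recovered)
Reagents that add atoms: methanol, CO
Why: Cinchona-alkaloid-mediated desymmetrising methanolysis of a meso cyclic anhydride, in which the alkaloid directs methanol to one of the two enantiotopic carbonyl groups and so fixes both ring stereocentres.

Step 7
Reactants: 11 (1S,2R)-2-(methoxycarbonyl)cyclopentane-1-carboxylic acid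
Product: 13 (3aR,6aS)-hexahydro-1H-cyclopenta[c]furan-1-one, via hydroxy acid 12 (not isolated)
Conditions: LiBEt3H (3.2 equiv), THF, 0 °C → rt; 2 M HCl, rt
Reagents that add atoms: none
Why: Chemoselective hydride reduction: LiBEt3H reduces the methyl ester but not the lithium carboxylate, and on acidification the cis hydroxy acid closes to the γ-lactone with both stereocentres unchanged.

Step 8
Reactants: 13 (3aR,6aS)-hexahydro-1H-cyclopenta[c]furan-1-one
Product: 15 (3aR,6aS)-6a-methylhexahydro-1H-cyclopenta[c]furan-1-one, via lithium enolate 14 (not isolated)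
Conditions: LiN(i-Pr)2 (1.1 equiv), THF, −78 °C; MeI, −78 → −20 °C
Reagents that add atoms: iodomethane, CI
Why: Lactone enolate alkylation: the planar enolate carbon can accept the methyl group only on the face that keeps the bicyclo[3.3.0] lactone cis-fused, so the untouched ring-fusion CH centre dictates the configuration of the new quaternary carbon (C5' of the target).

Step 9
Reactants: 15 (3aR,6aS)-6a-methylhexahydro-1H-cyclopenta[c]furan-1-one
Product: 16 [(1S,2R)-2-(hydroxymethyl)-1-methylcyclopentyl]methanol
Conditions: LiAlH4, THF, 0 °C → rt; Na2SO4·10H2O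
Reagents that add atoms: none
Why: Hydride reduction of the lactone gives a diol whose two hydroxymethyl arms differ (neopentyl on the quaternary carbon, unhindered on the CH carbon), so no symmetry is regained.

Step 10
Reactants: 16 [(1S,2R)-2-(hydroxymethyl)-1-methylcyclopentyl]methanol
Product: 17 (3aS,6aR)-3a-methylhexahydro-1H-cyclopenta[c]furan-1-one
Conditions: TEMPO (10 mol%), PhI(OAc)2 (2.5 equiv), CH2Cl2, rt
Reagents that add atoms: none
Why: Oxoammonium-mediated oxidative lactonisation oxidises the less hindered, non-neopentyl carbinol first, the lactol closes and is oxidised on, which transposes the carbonyl to the carbon that becomes C3' and makes the remaining ring-fusion CH enolisable.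

Step 11
Reactants: 17 (3aS,6aR)-3a-methylhexahydro-1H-cyclopenta[c]furan-1-one
Product: 19 (3aS,6aR)-3a,6a-dimethylhexahydro-1H-cyclopenta[c]furan-1-one, via lithium enolate 18 (not isolated)
Conditions: LiN(i-Pr)2 (1.2 equiv), THF/DMPU, −78 °C; MeI, −78 → 0 °C
Reagents that add atoms: iodomethane, CI
Why: Second lactone enolate alkylation, again restricted to the face that preserves the cis ring fusion, so the existing quaternary centre controls the new one (C4') and the two methyl groups end up cis.

Step 12
Reactants: 19 (3aS,6aR)-3a,6a-dimethylhexahydro-1H-cyclopenta[c]furan-1-one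
Product: 22 (1R,2S)-1,2-dimethyl-2-({[tri(propan-2-yl)silyl]oxy}methyl)cyclopentane-1-carboxylic acid, via potassium hydroxy carboxylate 20 (not isolated), via silyl ester silyl ether 21 (not isolated)
Conditions: KOH (1.1 equiv), MeOH/H2O, 65 °C, then evaporation; TIPSCl (2.5 equiv), imidazole, DMAP (cat.), DMF, 45 °C; AcOH/THF/H2O, rt
Reagents that add atoms: potassium hydroxide, [K+].[OH-]; chlorotriisopropylsilane, CC(C)[Si](Cl)(C(C)C)C(C)C
Why: Saponification, silylation of both the alcohol and the carboxylate, and mild hydrolysis of the labile silyl ester is the standard way to open a lactone to a silyloxy acid, and it differentiates the two one-carbon arms without passing through the meso diol.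

Step 13
Reactants: 22 (1R,2S)-1,2-dimethyl-2-({[tri(propan-2-yl)silyl]oxy}methyl)cyclopentane-1-carboxylic acid
Product: 23 [(1R,2S)-1,2-dimethyl-2-({[tri(propan-2-yl)silyl]oxy}methyl)cyclopentyl]methanol
Conditions: BH3·SMe2, THF, 0 °C → rt; aq. work-up
Reagents that add atoms: none
Why: Borane reduces the free carboxylic acid chemoselectively to the primary alcohol through an acyloxyborane and leaves the silyl ether untouched.

Step 14
Reactants: 23 [(1R,2S)-1,2-dimethyl-2-({[tri(propan-2-yl)silyl]oxy}methyl)cyclopentyl]methanol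
Product: 24 {[(1S,2R)-2-(iodomethyl)-1,2-dimethylcyclopentyl]methoxy}tri(propan-2-yl)silane
Conditions: I2, PPh3, imidazole, toluene, 80 °C
Reagents that add atoms: iodine, II
Why: Appel-type iodination with PPh3, I2 and imidazole, heated because the substitution takes place at a neopentyl carbon, the bulky silyl group being chosen to keep the neighbouring ether oxygen from taking part.

Step 15
Reactants: 24 {[(1S,2R)-2-(iodomethyl)-1,2-dimethylcyclopentyl]methoxy}tri(propan-2-yl)silane; 9 2-[(2R)-6-methoxy-2,8-dimethyl-2H-chromen-2-yl]acetaldehyde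
Product: 27 1-[(1S,2S)-1,2-dimethyl-2-({[tri(propan-2-yl)silyl]oxy}methyl)cyclopentyl]-3-[(2R)-6-methoxy-2,8-dimethyl-2H-chromen-2-yl]propan-2-ol (both C2' epimers), via alkyllithium 25 (not isolated), via alkylcerium dichloride 26 (not isolated)
Conditions: t-BuLi (2.1 equiv), Et2O/pentane, −78 °C; CeCl3 (dried), THF, −78 °C; 9, −78 °C; aq. NH4Cl
Reagents that add atoms: none
Why: Lithium–iodine exchange with two equivalents of t-BuLi gives the primary alkyllithium, transmetalation to the weakly basic organocerium reagent allows clean 1,2-addition to the enolisable aldehyde and forms C2'–C3', and the new C2' carbinol, formed as both epimers, is oxidised to the ketone in step 19.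

Step 16
Reactants: 27 silyl ether alcohol (both C2' epimers)
Product: 28 1-[(1S,2S)-2-(hydroxymethyl)-1,2-dimethylcyclopentyl]-3-[(2R)-6-methoxy-2,8-dimethyl-2H-chromen-2-yl]propan-2-ol (both C2' epimers)
Conditions: Bu4NF, THF, rt
Reagents that add atoms: none
Why: Fluoride-mediated cleavage of the silyl ether frees the primary alcohol and touches nothing else.

Step 17
Reactants: 28 diol (both C2' epimers)
Product: 29 (4aS,7aS)-3-{[(2R)-6-methoxy-2,8-dimethyl-2H-chromen-2-yl]methyl}-4a,7a-dimethylhexahydrocyclopenta[c]pyran-1(3H)-one (both C3 epimers)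
Conditions: TEMPO (20 mol%), PhI(OAc)2 (2.5 equiv), CH2Cl2, rt
Reagents that add atoms: none
Why: The same oxoammonium oxidative lactonisation oxidises the primary alcohol in preference to the hindered secondary one, the C2' hydroxyl traps the aldehyde as a six-membered lactol and this is oxidised to the δ-lactone, which brings C9' to the acyl level and masks the C2' oxygen in one operation.

Step 18
Reactants: 29 δ-lactone (both C3 epimers); 30 2-methylbut-3-yn-2-ol
Product: 32 1-{(1S,2S)-2-[2-hydroxy-3-((2R)-6-methoxy-2,8-dimethyl-2H-chromen-2-yl)propyl]-1,2-dimethylcyclopentyl}-4-hydroxy-4-methylpent-2-yn-1-one (both C2' epimers), via dilithio alkynol 31 (not isolated)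
Conditions: 30 (3 equiv), n-BuLi (6 equiv), THF, −78 → 0 °C; 29, −78 → 0 °C; aq. NH4Cl
Reagents that add atoms: none
Why: Acetylide addition to a lactone stops at the ketone level because the tetrahedral lithium hemiketal survives until work-up, so the ynone is formed and the C2' hydroxyl released, with no acidic C–H in 29 to quench the nucleophile.

Step 19
Reactants: 32 hydroxy ynone (both C2' epimers)
Product: 33 1-{(1S,2S)-2-[3-((2R)-6-methoxy-2,8-dimethyl-2H-chromen-2-yl)-2-oxopropyl]-1,2-dimethylcyclopentyl}-4-hydroxy-4-methylpent-2-yn-1-one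
Conditions: Dess–Martin periodinane, NaHCO3, CH2Cl2, 0 °C → rt, dark
Reagents that add atoms: none
Why: Dess–Martin oxidation converts the only secondary alcohol (reacting through the open hydroxy ketone tautomer) into the C2' ketone under buffered, non-basic conditions that leave the tertiary alcohol, the ynone and the base-sensitive β-aryloxy ketone at C2 intact.

Step 20
Reactants: 33 diketone ynone
Product: 34 (Z)-1-{(1S,2S)-2-[3-((2R)-6-methoxy-2,8-dimethyl-2H-chromen-2-yl)-2-oxopropyl]-1,2-dimethylcyclopentyl}-4-hydroxy-4-methylpent-2-en-1-one (CNP0137762.2)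
Conditions: H2 (1 atm), 5% Pd/CaCO3 poisoned with Pb(OAc)2, quinoline, EtOAc, rt, dark
Reagents that add atoms: none
Why: Lindlar semihydrogenation delivers both hydrogens to the same face of the alkyne on lead-poisoned palladium, giving the (Z)-enone, while the conjugated ring alkene and the two ketones are not reduced under these conditions.

## Compound list

1 | ethyl acetate | CCOC(C)=O | starting material
2 | ethynylmagnesium bromide | C#C[Mg]Br | starting material
3 | 3-methylpenta-1,4-diyn-3-ol | CC(O)(C#C)C#C | intermediate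
4 | methyl 3-methylpenta-1,4-diyn-3-yl carbonate | COC(=O)OC(C)(C#C)C#C | intermediate
5 | 4-methoxy-2-methylphenol | COc1ccc(O)c(C)c1 | starting material
6 | 4-methoxy-2-methyl-1-[(3-methylpenta-1,4-diyn-3-yl)oxy]benzene (achiral, two enantiotopic ethynyl groups) | COc1ccc(OC(C)(C#C)C#C)c(C)c1 | intermediate
7 | (2S)-2-ethynyl-6-methoxy-2,8-dimethyl-2H-chromene | COc1cc(C)c2c(c1)C=C[C@@](C)(C#C)O2 | intermediate
8 | dicyclohexyl{(E)-2-[(2R)-6-methoxy-2,8-dimethyl-2H-chromen-2-yl]ethenyl}borane | COc1cc(C)c2c(c1)C=C[C@@](C)(/C=C/B(C1CCCCC1)C1CCCCC1)O2 | intermediate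
9 | 2-[(2R)-6-methoxy-2,8-dimethyl-2H-chromen-2-yl]acetaldehyde | COc1cc(C)c2c(c1)C=C[C@@](C)(CC=O)O2 | intermediate
10 | cis-cyclopentane-1,2-dicarboxylic anhydride (meso) | [C@H]12CCC[C@H]1C(=O)OC2=O | starting material
11 | (1S,2R)-2-(methoxycarbonyl)cyclopentane-1-carboxylic acid | COC(=O)[C@@H]1CCC[C@@H]1C(=O)O | intermediate
12 | (1S,2R)-2-(hydroxymethyl)cyclopentane-1-carboxylic acid | OC[C@@H]1CCC[C@@H]1C(=O)O | intermediate
13 | (3aR,6aS)-hexahydro-1H-cyclopenta[c]furan-1-one (cis-fused) | O=C1OC[C@@H]2CCC[C@H]12 | intermediate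
14 | lithium enolate of 13 | [Li+].[O-]C1=C2CCC[C@H]2CO1 | intermediate
15 | (3aR,6aS)-6a-methylhexahydro-1H-cyclopenta[c]furan-1-one | O=C1OC[C@@H]2CCC[C@]12C | intermediate
16 | [(1S,2R)-2-(hydroxymethyl)-1-methylcyclopentyl]methanol | OC[C@@]1(C)CCC[C@H]1CO | intermediate
17 | (3aS,6aR)-3a-methylhexahydro-1H-cyclopenta[c]furan-1-one | O=C1OC[C@@]2(C)CCC[C@@H]12 | intermediate
18 | lithium enolate of 17 | [Li+].[O-]C1=C2CCC[C@]2(C)CO1 | intermediate
19 | (3aS,6aR)-3a,6a-dimethylhexahydro-1H-cyclopenta[c]furan-1-one (cis methyls) | O=C1OC[C@@]2(C)CCC[C@@]12C | intermediate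
20 | potassium (1R,2S)-2-(hydroxymethyl)-1,2-dimethylcyclopentane-1-carboxylate | [K+].[O-]C(=O)[C@]1(C)CCC[C@]1(C)CO | intermediate
21 | tri(propan-2-yl)silyl (1R,2S)-1,2-dimethyl-2-({[tri(propan-2-yl)silyl]oxy}methyl)cyclopentane-1-carboxylate | CC(C)[Si](OC(=O)[C@]1(C)CCC[C@]1(C)CO[Si](C(C)C)(C(C)C)C(C)C)(C(C)C)C(C)C | intermediate
22 | (1R,2S)-1,2-dimethyl-2-({[tri(propan-2-yl)silyl]oxy}methyl)cyclopentane-1-carboxylic acid | OC(=O)[C@]1(C)CCC[C@]1(C)CO[Si](C(C)C)(C(C)C)C(C)C | intermediate
23 | [(1R,2S)-1,2-dimethyl-2-({[tri(propan-2-yl)silyl]oxy}methyl)cyclopentyl]methanol | OC[C@]1(C)CCC[C@]1(C)CO[Si](C(C)C)(C(C)C)C(C)C | intermediate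
24 | {[(1S,2R)-2-(iodomethyl)-1,2-dimethylcyclopentyl]methoxy}tri(propan-2-yl)silane | IC[C@]1(C)CCC[C@]1(C)CO[Si](C(C)C)(C(C)C)C(C)C | intermediate
25 | [(1R,2S)-1,2-dimethyl-2-({[tri(propan-2-yl)silyl]oxy}methyl)cyclopentyl]methyllithium | [Li]C[C@]1(C)CCC[C@]1(C)CO[Si](C(C)C)(C(C)C)C(C)C | intermediate
26 | dichloro{[(1R,2S)-1,2-dimethyl-2-({[tri(propan-2-yl)silyl]oxy}methyl)cyclopentyl]methyl}cerium | Cl[Ce](Cl)C[C@]1(C)CCC[C@]1(C)CO[Si](C(C)C)(C(C)C)C(C)C | intermediate
27 | 1-[(1S,2S)-1,2-dimethyl-2-({[tri(propan-2-yl)silyl]oxy}methyl)cyclopentyl]-3-[(2R)-6-methoxy-2,8-dimethyl-2H-chromen-2-yl]propan-2-ol (both C2' epimers) | COc1cc(C)c2c(c1)C=C[C@@](C)(CC(O)C[C@]1(C)CCC[C@]1(C)CO[Si](C(C)C)(C(C)C)C(C)C)O2 | intermediate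
28 | 1-[(1S,2S)-2-(hydroxymethyl)-1,2-dimethylcyclopentyl]-3-[(2R)-6-methoxy-2,8-dimethyl-2H-chromen-2-yl]propan-2-ol (both C2' epimers) | COc1cc(C)c2c(c1)C=C[C@@](C)(CC(O)C[C@]1(C)CCC[C@]1(C)CO)O2 | intermediate
29 | (4aS,7aS)-3-{[(2R)-6-methoxy-2,8-dimethyl-2H-chromen-2-yl]methyl}-4a,7a-dimethylhexahydrocyclopenta[c]pyran-1(3H)-one (both C3 epimers) | COc1cc(C)c2c(c1)C=C[C@@](C)(CC1C[C@]3(C)CCC[C@]3(C)C(=O)O1)O2 | intermediate
30 | 2-methylbut-3-yn-2-ol | CC(C)(O)C#C | starting material
31 | dilithium salt of 30 (lithium alkoxide and lithium acetylide) | [Li+].[Li+].CC(C)([O-])C#[C-] | intermediate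
32 | 1-{(1S,2S)-2-[2-hydroxy-3-((2R)-6-methoxy-2,8-dimethyl-2H-chromen-2-yl)propyl]-1,2-dimethylcyclopentyl}-4-hydroxy-4-methylpent-2-yn-1-one (both C2' epimers) | COc1cc(C)c2c(c1)C=C[C@@](C)(CC(O)C[C@]1(C)CCC[C@]1(C)C(=O)C#CC(C)(C)O)O2 | intermediate
33 | 1-{(1S,2S)-2-[3-((2R)-6-methoxy-2,8-dimethyl-2H-chromen-2-yl)-2-oxopropyl]-1,2-dimethylcyclopentyl}-4-hydroxy-4-methylpent-2-yn-1-one | COc1cc(C)c2c(c1)C=C[C@@](C)(CC(=O)C[C@]1(C)CCC[C@]1(C)C(=O)C#CC(C)(C)O)O2 | intermediate
34 | (Z)-1-{(1S,2S)-2-[3-((2R)-6-methoxy-2,8-dimethyl-2H-chromen-2-yl)-2-oxopropyl]-1,2-dimethylcyclopentyl}-4-hydroxy-4-methylpent-2-en-1-one | COc1cc(C)c2c(c1)C=C[C@@](C)(CC(=O)C[C@]1(C)CCC[C@]1(C)C(=O)/C=C\C(C)(C)O)O2 | target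

## Step count and risks

Total step count: 20. Longest linear sequence: 15 steps (10 → 34, steps 6–20); the chromene branch (steps 1–5) joins at step 15.

Steps most likely to fail:

1. Step 4 (key step). The catalyst may discriminate poorly between the two enantiotopic alkynes, the free terminal alkyne may tie up the cationic gold as an unreactive acetylide, or acid traces may ionise the bis-propargylic C–O bond. Fallback, setting out from 6: the achiral complex Ph3PAuNTf2 (CH2Cl2, rt) carries out the known racemic 6-endo hydroarylation of aryl propargyl ethers and gives racemic 2-ethynyl-6-methoxy-2,8-dimethyl-2H-chromene F1. Its enantiomers are separated by preparative chromatography on a chiral stationary phase; the (2S)-enantiomer is 7, where the route is rejoined, and the (2R)-enantiomer F2 is set aside.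

2. Step 14. Substitution at the doubly hindered neopentyl carbon may be slower than attack of the neighbouring silyl ether oxygen on the activated carbinol (desilylative closure to a cyclic ether) or than a 1,2-shift. Fallback, setting out from 23 and avoiding any substitution at that carbon: Dess–Martin oxidation gives (1R,2S)-1,2-dimethyl-2-({[tri(propan-2-yl)silyl]oxy}methyl)cyclopentane-1-carbaldehyde F3. Reductive thioetherification (PhSH, Et3SiH, CF3CO2H, CH2Cl2) gives the phenyl sulfide {[(1S,2R)-1,2-dimethyl-2-[(phenylsulfanyl)methyl]cyclopentyl]methoxy}tri(propan-2-yl)silane F4. Reductive lithiation with lithium 4,4'-di-tert-butylbiphenylide (THF, −78 °C) cleaves the C–S bond and returns the route at alkyllithium 25, which goes on to 27 as in step 15.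

3. Step 20. Over-reduction of the enone, Z-to-E isomerisation on the catalyst, or cyclisation of the γ-hydroxy ynone before it is reduced may erode the (Z)-enone. Fallback, setting out from 29, with the Z geometry fixed in the nucleophile instead:
   - 30 is iodinated (N-iodosuccinimide, AgNO3 cat.) to 4-iodo-2-methylbut-3-yn-2-ol F5.
   - Diimide reduction (2-nitrobenzenesulfonyl hydrazide, Et3N) gives (Z)-4-iodo-2-methylbut-3-en-2-ol F6, which is silylated (Et3SiOTf, 2,6-lutidine) to its triethylsilyl ether F7.
   - Lithium–iodine exchange (t-BuLi, Et2O, −78 °C) gives the (Z)-alkenyllithium F8, which opens lactone 29 to the hydroxy (Z)-enone silyl ether F9.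
   - Dess–Martin oxidation gives the diketone silyl ether F10, and AcOH/THF/H2O removes the silyl group to return the route at 34.

Further compounds
F1 | step 4 | racemic 2-ethynyl-6-methoxy-2,8-dimethyl-2H-chromene | COc1cc(C)c2c(c1)C=CC(C)(C#C)O2
F2 | step 4 | (2R)-2-ethynyl-6-methoxy-2,8-dimethyl-2H-chromene | COc1cc(C)c2c(c1)C=C[C@](C)(C#C)O2
F3 | step 14 | (1R,2S)-1,2-dimethyl-2-({[tri(propan-2-yl)silyl]oxy}methyl)cyclopentane-1-carbaldehyde | O=C[C@]1(C)CCC[C@]1(C)CO[Si](C(C)C)(C(C)C)C(C)C
F4 | step 14 | {[(1S,2R)-1,2-dimethyl-2-[(phenylsulfanyl)methyl]cyclopentyl]methoxy}tri(propan-2-yl)silane | c1ccc(cc1)SC[C@]1(C)CCC[C@]1(C)CO[Si](C(C)C)(C(C)C)C(C)C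
F5 | step 20 | 4-iodo-2-methylbut-3-yn-2-ol | CC(C)(O)C#CI
F6 | step 20 | (Z)-4-iodo-2-methylbut-3-en-2-ol | CC(C)(O)/C=C\I
F7 | step 20 | triethyl{[(Z)-4-iodo-2-methylbut-3-en-2-yl]oxy}silane | CC[Si](CC)(CC)OC(C)(C)/C=C\I
F8 | step 20 | (Z)-[3-methyl-3-(triethylsilyloxy)but-1-en-1-yl]lithium | CC[Si](CC)(CC)OC(C)(C)/C=C\[Li]
F9 | step 20 | (Z)-1-{(1S,2S)-2-[2-hydroxy-3-((2R)-6-methoxy-2,8-dimethyl-2H-chromen-2-yl)propyl]-1,2-dimethylcyclopentyl}-4-methyl-4-(triethylsilyloxy)pent-2-en-1-one | COc1cc(C)c2c(c1)C=C[C@@](C)(CC(O)C[C@]1(C)CCC[C@]1(C)C(=O)/C=C\C(C)(C)O[Si](CC)(CC)CC)O2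
F10 | step 20 | (Z)-1-{(1S,2S)-2-[3-((2R)-6-methoxy-2,8-dimethyl-2H-chromen-2-yl)-2-oxopropyl]-1,2-dimethylcyclopentyl}-4-methyl-4-(triethylsilyloxy)pent-2-en-1-one | COc1cc(C)c2c(c1)C=C[C@@](C)(CC(=O)C[C@]1(C)CCC[C@]1(C)C(=O)/C=C\C(C)(C)O[Si](CC)(CC)CC)O2
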